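**Narrow solution.** In this flask the solution holds at most 6.00% of the charge as starting material, less than the 70.0% of target that reagent, the limiting reagent, allows, so the solid has to keep feeding the solution.

    starting material + reagent + target → 2 target (k1 = 0.071 M⁻² s⁻¹)
    starting material + reagent → target (k2 = 2.7 × 10⁻⁶ M⁻¹ s⁻¹)
    solid substrate ⇌ starting material, rate k3*(cs3 - [starting material]) while solid is left; crystals form when [starting material] > cs3 (cs3 = 0.12 M, k3 = 0.017 s⁻¹)

solid substrate 2.0 M; reagent 0.700 equiv; time 15 min

1. how much target there is at 15 min, in percent of the solid substrate charged
2. the change that raises the amount of target at 15 min, in percent of the solid substrate charged most ("none" if none brings more than 2 percentage points) (south / west / north-east / none)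
3. amount of target at 15 min, in percent of the solid substrate charged, after south

**Growth clock.** I count amounts as fractions of the solid substrate charged. In a saturated solution step 1 multiplies target at 0.716 min⁻¹, a pseudo-first-order growth. Step 2 matters as a seed: it equals step 1 when target is 0.00190%, and target grows as if it had started from there, which gives an induction period. The solution needs about 58.8 s to fill, so the run offers 10.0 e-foldings.

**Crossing amount.** I carry the crossing amount: the fraction of target at which step 1 uses saturated starting material as fast as the solid replaces it, 8.55%. Solubility cancels from it. While solid is left, dissolved starting material stands near solubility divided by one plus target over the crossing amount, and that crossing amount is to be divided by the fraction of reagent still left. The clock is then spent in two parts: the logarithm of target over the seed, and target over the crossing amount.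

**My reckoning.** Reaching the crossing amount costs 8.41 e-foldings. The remainder, each buying one crossing amount, gives 13.9%. Doubling the solubility doubles the clock and keeps the crossing amount; doubling the reagent doubles the clock and halves it; doubling the dissolution coefficient doubles it. This ranks south first. There I take the logarithm at the reagent's limit and allow my own round 2.3 for thinning reagent, giving 62.0%.

**The forecast.** It gives 11.5% (8% to 17%), south, and 65% (57% to 69%), holding that solubility “doubles both the autocatalytic growth rate and the dissolution ceiling”. Its figures differ somewhat from mine.

**The result.** The simulation gives 12.2%, south with a gain of 53 percentage points, and 65.0%. Reckoned on the reagent left in this flask at 15.0 min, the crossing amount is 10.4%, and target, at 12.2%, stands above it, so the rule puts starting material at 2.75%, and it reads 2.94%. In the neighbour with 1.20 equiv of reagent the crossing amount is 7.42%, target reads 39.3%, the rule puts starting material at 0.953%, and it reads 0.962%.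

The constants used here were set for the occasion; the result is computed.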